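## Retrosynthetic overview

- The target is a 5-hydroxy-7-methoxyflavanone (ring A arene, ring C pyranone) carrying a 2,4-trans flavan at C6 (ring D arene, ring F pyran). The benzyl ether on the ring D 7-OH is removed last, and ring C is opened at O1–C2 (oxa-Michael) to the 2',6'-dihydroxy-4'-methoxychalcone 25.
- The strategy rests on ring A: oxygen at C5, C7 and C8a, the acyl carbon C4 on C4a and the flavan on C6 make it an acylphloroglucinol, a folded tetraketide. A 4-methoxy-2-pyrone already holds C5, C6, C7, C8 and C8a with their oxygens, so ring A is cut at C4a–C5 (Claisen) back to pyrone 23.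
- Pyrone 23 comes from acylation of the 6-methyl group, 4-O-methylation, and acid-mediated union of pyrone C3 with the ring D flavan-4-yl cation, trans to the 2-phenyl group.
- The flavan-4-ol comes from the (S)-flavanone, made by asymmetric conjugate addition of phenylboronic acid to a chromone; the chromone comes from 5-methoxyresorcinol, with the C8 oxygen installed by directed ortho-metalation.
- Order of ring formation: ring F on ring D (steps 7–8), then ring A (step 13), then ring C (step 14).

Key step: step 13

Remark on descriptors: the flavan C4 centre keeps one geometry (trans to the 2-phenyl group) from compound 18 to the target. Its CIP label is R while it carries the pyrone or the ring-opened enoate (18, 19, 21–24), because that substituent outranks C4a, and S once ring A is formed (25–27).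

Assumption: the sense of induction in steps 8 and 14 is taken from the closest models of each catalyst class; both catalysts are available in the mirror-image or pseudo-enantiomeric form, which would be used instead if the configuration found is the opposite one.

## Route

Step 1
Reactants: 1 5-methoxyresorcinol
Product: 2 1-methoxy-3,5-bis(methoxymethoxy)benzene
Conditions: NaH (2.4 equiv), MOMCl (2.4 equiv), DMF, 0 °C to rt
Reagents that add atoms: chloromethyl methyl ether, COCCl
Why: Williamson-type O-alkylation of both phenoxides gives the bis-acetal, which directs the lithiation of step 2 and is later removed by mild acid.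

Step 2
Reactants: 2 1-methoxy-3,5-bis(methoxymethoxy)benzene
Product: 5 4-methoxy-2,6-bis(methoxymethoxy)phenol, via aryllithium 3 (not isolated), via dimethyl arylboronate 4 (not isolated)
Conditions: n-BuLi, THF, 0 °C; B(OCH3)3, −78 °C to rt; 30% H2O2, aq NaOH, 0 °C
Reagents that add atoms: hydrogen peroxide, OO
Why: Directed ortho-metalation should take place at the ring position flanked by the two methoxymethoxy groups (two chelating directors, each stronger than methoxy), and borylation followed by oxidative aryl migration from boron to oxygen gives the phenol.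

Step 3
Reactants: 5 4-methoxy-2,6-bis(methoxymethoxy)phenol
Product: 6 2,5-dimethoxy-1,3-bis(methoxymethoxy)benzene
Conditions: CH3I, K2CO3, acetone, reflux
Reagents that add atoms: iodomethane, CI
Why: Williamson methylation of the only free phenol; the acetals are stable to base.

Step 4
Reactants: 6 2,5-dimethoxy-1,3-bis(methoxymethoxy)benzene
Product: 7 2,5-dimethoxybenzene-1,3-diol
Conditions: conc. HCl (cat.), CH3OH, 50 °C
Reagents that add atoms: none
Why: Acid-catalysed acetal exchange with methanol removes both methoxymethyl groups as dimethoxymethane, while the aryl methyl ethers are untouched.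

Step 5
Reactants: 7 2,5-dimethoxybenzene-1,3-diol
Product: 9 1-(2,4-dihydroxy-3,6-dimethoxyphenyl)ethanone, via ketiminium chloride 8 (not isolated)
Conditions: CH3CN, ZnCl2, HCl (g), Et2O, 0 °C; then H2O, reflux
Reagents that add atoms: acetonitrile, CC#N; water, O
Why: Hoesch acylation; the two free ring positions are equivalent by symmetry and activated ortho and para by the hydroxyls, the ketiminium salt deactivates the ring against a second acylation, and hydrolysis gives the ketone.

Step 6
Reactants: 9 1-(2,4-dihydroxy-3,6-dimethoxyphenyl)ethanone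
Product: 10 1-[4-(benzyloxy)-2-hydroxy-3,6-dimethoxyphenyl]ethanone
Conditions: BnBr (1.05 equiv), K2CO3, acetone, reflux
Reagents that add atoms: benzyl bromide, BrCc1ccccc1
Why: Williamson benzylation should take the more acidic, non-chelated 4-hydroxyl, because the 2-hydroxyl is held in a hydrogen bond to the ketone.

Step 7
Reactants: 10 1-[4-(benzyloxy)-2-hydroxy-3,6-dimethoxyphenyl]ethanone
Product: 12 7-(benzyloxy)-5,8-dimethoxy-4H-chromen-4-one, via enaminone 11 (not isolated)
Conditions: (CH3)2NCH(OCH3)2, toluene, 100 °C; then conc. HCl, CH2Cl2, rt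
Reagents that add atoms: N,N-dimethylformamide dimethyl acetal, COC(OC)N(C)C
Why: Enaminone chromone synthesis; the methyl ketone condenses with the amide acetal, and under acid the phenol adds to the enaminone β-carbon and dimethylamine is lost.

Step 8
Reactants: 12 7-(benzyloxy)-5,8-dimethoxy-4H-chromen-4-one; 13 phenylboronic acid
Product: 14 (2S)-7-(benzyloxy)-5,8-dimethoxy-2-phenylchroman-4-one
Conditions: 13 (2 equiv), Pd(OCOCF3)2 (5 mol%), (R)-4-tert-butyl-2-(pyridin-2-yl)-4,5-dihydrooxazole (6 mol%), NH4PF6 (30 mol%), H2O (5 equiv), ClCH2CH2Cl, 60 °C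
Reagents that add atoms: none
Why: Palladium-catalysed asymmetric conjugate addition of an arylboronic acid to a chromone (transmetalation, face-selective carbopalladation of C2=C3, protonolysis of the palladium enolate); the pyridine-oxazoline ligand sets C2, and the (R)-ligand is chosen on the model of β-substituted cyclic enones, where the (S)-ligand delivers the aryl group to the opposite face.

Step 9
Reactants: 14 (2S)-7-(benzyloxy)-5,8-dimethoxy-2-phenylchroman-4-one
Product: 15 (2S,4S)-7-(benzyloxy)-5,8-dimethoxy-2-phenylchroman-4-ol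
Conditions: NaBH4, CH3OH–THF, 0 °C
Reagents that add atoms: none
Why: Hydride reduction of the aryl ketone, with axial delivery expected to give mainly the 2,4-cis alcohol; the C4 configuration does not matter because this centre is ionised in step 10.

Step 10
Reactants: 15 (2S,4S)-7-(benzyloxy)-5,8-dimethoxy-2-phenylchroman-4-ol; 16 4-hydroxy-6-methyl-2H-pyran-2-one
Product: 18 3-[(2S,4R)-7-(benzyloxy)-5,8-dimethoxy-2-phenylchroman-4-yl]-4-hydroxy-6-methyl-2H-pyran-2-one, via flavan-4-yl cation 17 (not isolated)
Conditions: 16 (3 equiv), TsOH·H2O (10 mol%), 1,4-dioxane, 40 °C, slow addition of 15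
Reagents that add atoms: none
Why: Friedel–Crafts-type alkylation of a cyclic 1,3-dicarbonyl by a benzylic alcohol; the cation is stabilised by the 5-methoxy and 7-benzyloxy groups, and C3 of the hydroxypyrone should attack axially on the half-chair with the 2-phenyl group equatorial, while the peri 5-methoxy group also makes the pseudoaxial C4 substituent the more stable one, so the 2,4-trans product is expected and O-alkylation is reversible under the acid.

Step 11
Reactants: 18 3-[(2S,4R)-7-(benzyloxy)-5,8-dimethoxy-2-phenylchroman-4-yl]-4-hydroxy-6-methyl-2H-pyran-2-one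
Product: 19 3-[(2S,4R)-7-(benzyloxy)-5,8-dimethoxy-2-phenylchroman-4-yl]-4-methoxy-6-methyl-2H-pyran-2-one
Conditions: (CH3O)2SO2, K2CO3, acetone, reflux
Reagents that add atoms: dimethyl sulfate, COS(=O)(=O)OC
Why: O-methylation of the vinylogous acid under these conditions is known to favour the 4-methoxy-2-pyrone over the 2-methoxy-4-pyrone; any minor isomer would be removed by chromatography.

Step 12
Reactants: 19 3-[(2S,4R)-7-(benzyloxy)-5,8-dimethoxy-2-phenylchroman-4-yl]-4-methoxy-6-methyl-2H-pyran-2-one; 20 (E)-N-methoxy-N-methylcinnamamide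
Product: 23 3-[(2S,4R)-7-(benzyloxy)-5,8-dimethoxy-2-phenylchroman-4-yl]-4-methoxy-6-[(3E)-2-oxo-4-phenylbut-3-en-1-yl]-2H-pyran-2-one, via lithiated pyrone 21 (not isolated), via lithium hemiaminal adduct 22 (not isolated)
Conditions: LiN(iPr)2 (1.15 equiv), THF, −78 °C; 20 (1.3 equiv), −78 to −40 °C; aq NH4Cl
Reagents that add atoms: none
Why: Kinetic deprotonation of the 6-methyl group gives the extended enolate (C3 is blocked and the flavan C4–H is not acidic), and acylation by the N-methoxy-N-methylamide stops at the chelated adduct until the quench, which avoids proton transfer to the product and favours carbonyl over conjugate attack.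

Step 13
Reactants: 23 3-[(2S,4R)-7-(benzyloxy)-5,8-dimethoxy-2-phenylchroman-4-yl]-4-methoxy-6-[(3E)-2-oxo-4-phenylbut-3-en-1-yl]-2H-pyran-2-one
Product: 25 (2E)-1-{3-[(2S,4S)-7-(benzyloxy)-5,8-dimethoxy-2-phenylchroman-4-yl]-2,6-dihydroxy-4-methoxyphenyl}-3-phenylprop-2-en-1-one, via ring-opened methyl ester 24 (not isolated)
Conditions: Mg(OCH3)2 (6 equiv), CH3OH, reflux; then 1 M HCl, 0 °C
Reagents that add atoms: none
Why: Methoxide adds to the lactone carbonyl and opens the pyrone to methyl ester 24, in which the ester carbon and the C4 methylene stay cis across the enol ether double bond as they were in the ring (2E by the CIP rules). The magnesium-chelated enolate of the methylene between the two ketones then attacks the ester carbonyl in a 6-exo-trig Claisen condensation, methoxide leaves and the cyclohexadienone tautomerises to the arene, which forms the C4a–C5 bond and closes ring A. The closest known reaction is the Mg(OCH3)2-induced conversion of 6-(2-oxoalkyl)-4-methoxy-2-pyrones into acylphloroglucinol monomethyl ethers, applied here to a pyrone branched at C3. No stereocentre is formed, and the two centres of ring F are untouched because neither C–H is acidic towards alkoxide. The step needs Claisen closure to win over aldol closure and over attack of an enol oxygen on the enol ether carbon; the aldol mode is shut because the former pyrone C3 is a fully substituted enol ether carbon, and magnesium chelation keeps the diketone as a carbon nucleophile next to the ester. The place of every ring A substituent follows from the pyrone connectivity, so the flavan can only end up between the methoxy group and the hydroxyl that comes from the lactone carbonyl.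

Step 14
Reactants: 25 (2E)-1-{3-[(2S,4S)-7-(benzyloxy)-5,8-dimethoxy-2-phenylchroman-4-yl]-2,6-dihydroxy-4-methoxyphenyl}-3-phenylprop-2-en-1-one
Product: 26 (2R)-6-[(2S,4S)-7-(benzyloxy)-5,8-dimethoxy-2-phenylchroman-4-yl]-5-hydroxy-7-methoxy-2-phenylchroman-4-one
Conditions: 1-[3,5-bis(trifluoromethyl)phenyl]-3-[(8S,9S)-6'-methoxycinchonan-9-yl]thiourea (10 mol%), toluene, 0 °C to rt
Reagents that add atoms: none
Why: Intramolecular oxa-Michael addition of a 2'-hydroxychalcone under bifunctional catalysis (quinuclidine on the phenol, thiourea on the enone), closing ring C 6-endo-trig through the 6'-hydroxyl next to the ring hydrogen and not through the 2'-hydroxyl wedged between the carbonyl and the flavan; the catalyst should set C2 as R, and the residual C2 epimer is a diastereomer that chromatography can remove.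

Step 15
Reactants: 26 (2R)-6-[(2S,4S)-7-(benzyloxy)-5,8-dimethoxy-2-phenylchroman-4-yl]-5-hydroxy-7-methoxy-2-phenylchroman-4-one
Product: 27 (2R)-5-hydroxy-6-[(2S,4S)-7-hydroxy-5,8-dimethoxy-2-phenylchroman-4-yl]-7-methoxy-2-phenylchroman-4-one (CNP0301559.1)
Conditions: H2 (1 atm), 10% Pd on carbon, EtOAc, rt
Reagents that add atoms: none
Why: Hydrogenolysis of the benzyl aryl ether under neutral conditions, which spare the cyclic benzylic C2–O bonds and the hydrogen-bonded ketone and do not open the base-sensitive 5-hydroxyflavanone.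

## Compound list

1 | 5-methoxyresorcinol | COc1cc(O)cc(O)c1 | starting material
2 | 1-methoxy-3,5-bis(methoxymethoxy)benzene | COCOc1cc(OC)cc(OCOC)c1 | intermediate
3 | [4-methoxy-2,6-bis(methoxymethoxy)phenyl]lithium | [Li]c1c(OCOC)cc(OC)cc1OCOC | intermediate (not isolated)
4 | dimethyl [4-methoxy-2,6-bis(methoxymethoxy)phenyl]boronate | COB(OC)c1c(OCOC)cc(OC)cc1OCOC | intermediate (not isolated)
5 | 4-methoxy-2,6-bis(methoxymethoxy)phenol | COCOc1cc(OC)cc(OCOC)c1O | intermediate
6 | 2,5-dimethoxy-1,3-bis(methoxymethoxy)benzene | COCOc1cc(OC)cc(OCOC)c1OC | intermediate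
7 | 2,5-dimethoxybenzene-1,3-diol | COc1cc(O)c(OC)c(O)c1 | intermediate
8 | 1-(2,4-dihydroxy-3,6-dimethoxyphenyl)ethan-1-iminium chloride | CC(=[NH2+])c1c(O)c(OC)c(O)cc1OC.[Cl-] | intermediate (not isolated)
9 | 1-(2,4-dihydroxy-3,6-dimethoxyphenyl)ethanone | CC(=O)c1c(O)c(OC)c(O)cc1OC | intermediate
10 | 1-[4-(benzyloxy)-2-hydroxy-3,6-dimethoxyphenyl]ethanone | CC(=O)c1c(O)c(OC)c(OCc2ccccc2)cc1OC | intermediate
11 | (2E)-1-[4-(benzyloxy)-2-hydroxy-3,6-dimethoxyphenyl]-3-(dimethylamino)prop-2-en-1-one | CN(C)/C=C/C(=O)c1c(O)c(OC)c(OCc2ccccc2)cc1OC | intermediate (not isolated)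
12 | 7-(benzyloxy)-5,8-dimethoxy-4H-chromen-4-one | COc1cc(OCc2ccccc2)c(OC)c2occc(=O)c12 | intermediate
13 | phenylboronic acid | OB(O)c1ccccc1 | starting material
14 | (2S)-7-(benzyloxy)-5,8-dimethoxy-2-phenylchroman-4-one | COc1cc(OCc2ccccc2)c(OC)c2c1C(=O)C[C@@H](c1ccccc1)O2 | intermediate
15 | (2S,4S)-7-(benzyloxy)-5,8-dimethoxy-2-phenylchroman-4-ol (2,4-cis) | O[C@H]1C[C@@H](c2ccccc2)Oc2c(OC)c(OCc3ccccc3)cc(OC)c21 | intermediate
16 | 4-hydroxy-6-methyl-2H-pyran-2-one | CC1=CC(O)=CC(=O)O1 | starting material
17 | (2S)-7-(benzyloxy)-5,8-dimethoxy-2-phenylchroman-4-ylium | COc1cc(OCc2ccccc2)c(OC)c2c1[CH+]C[C@@H](c1ccccc1)O2 | intermediate (not isolated)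
18 | 3-[(2S,4R)-7-(benzyloxy)-5,8-dimethoxy-2-phenylchroman-4-yl]-4-hydroxy-6-methyl-2H-pyran-2-one | CC1=CC(O)=C([C@@H]2C[C@@H](c3ccccc3)Oc3c(OC)c(OCc4ccccc4)cc(OC)c32)C(=O)O1 | intermediate
19 | 3-[(2S,4R)-7-(benzyloxy)-5,8-dimethoxy-2-phenylchroman-4-yl]-4-methoxy-6-methyl-2H-pyran-2-one | COC1=C([C@@H]2C[C@@H](c3ccccc3)Oc3c(OC)c(OCc4ccccc4)cc(OC)c32)C(=O)OC(C)=C1 | intermediate
20 | (E)-N-methoxy-N-methylcinnamamide | CON(C)C(=O)/C=C/c1ccccc1 | starting material
21 | {[3-((2S,4R)-7-(benzyloxy)-5,8-dimethoxy-2-phenylchroman-4-yl)-4-methoxy-2-oxo-2H-pyran-6-yl]methyl}lithium | [Li]CC1=CC(OC)=C([C@@H]2C[C@@H](c3ccccc3)Oc3c(OC)c(OCc4ccccc4)cc(OC)c32)C(=O)O1 | intermediate (not isolated)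
22 | lithium alkoxide of the N-methoxy-N-methyl hemiaminal formed from 21 and 20 | [Li]OC(CC1=CC(OC)=C([C@@H]2C[C@@H](c3ccccc3)Oc3c(OC)c(OCc4ccccc4)cc(OC)c32)C(=O)O1)(/C=C/c1ccccc1)N(C)OC | intermediate (not isolated)
23 | 3-[(2S,4R)-7-(benzyloxy)-5,8-dimethoxy-2-phenylchroman-4-yl]-4-methoxy-6-[(3E)-2-oxo-4-phenylbut-3-en-1-yl]-2H-pyran-2-one | O=C1OC(CC(=O)/C=C/c2ccccc2)=CC(OC)=C1[C@@H]1C[C@@H](c3ccccc3)Oc3c(OC)c(OCc4ccccc4)cc(OC)c31 | intermediate
24 | methyl (2E,8E)-2-[(2S,4R)-7-(benzyloxy)-5,8-dimethoxy-2-phenylchroman-4-yl]-3-methoxy-5,7-dioxo-9-phenylnona-2,8-dienoate | COC(=O)/C([C@@H]1C[C@@H](c2ccccc2)Oc2c(OC)c(OCc3ccccc3)cc(OC)c21)=C(/OC)CC(=O)CC(=O)/C=C/c1ccccc1 | intermediate (not isolated)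
25 | (2E)-1-{3-[(2S,4S)-7-(benzyloxy)-5,8-dimethoxy-2-phenylchroman-4-yl]-2,6-dihydroxy-4-methoxyphenyl}-3-phenylprop-2-en-1-one | COc1cc(O)c(C(=O)/C=C/c2ccccc2)c(O)c1[C@@H]1C[C@@H](c3ccccc3)Oc3c(OC)c(OCc4ccccc4)cc(OC)c31 | intermediate
26 | (2R)-6-[(2S,4S)-7-(benzyloxy)-5,8-dimethoxy-2-phenylchroman-4-yl]-5-hydroxy-7-methoxy-2-phenylchroman-4-one | COc1cc2c(c(O)c1[C@@H]1C[C@@H](c3ccccc3)Oc3c(OC)c(OCc4ccccc4)cc(OC)c31)C(=O)C[C@H](c1ccccc1)O2 | intermediate
27 | (2R)-5-hydroxy-6-[(2S,4S)-7-hydroxy-5,8-dimethoxy-2-phenylchroman-4-yl]-7-methoxy-2-phenylchroman-4-one | COc1cc2c(c(O)c1[C@@H]1C[C@@H](c3ccccc3)Oc3c(OC)c(O)cc(OC)c31)C(=O)C[C@H](c1ccccc1)O2 | target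

## Step count and risks

Total step count: 15. Longest linear sequence: 15 steps (1 to 27).

The three steps most likely to fail:

**Step 13.** Addition of methoxide to a lactone carbonyl flanked by the bulky C3 substituent may be slow. Other processes could then take over: closure of a side-chain enol oxygen onto the enol ether carbon, conjugate addition of methoxide to the enone, or premature and unselective closure of ring C during the acidic work-up. The fallback forms ring A's substitution pattern by electrophilic substitution instead of building the ring. It sets out from 15, which is ionised with TsOH·H2O in 1,4-dioxane in the presence of commercial 1-(2,6-dihydroxy-4-methoxyphenyl)ethanone (CC(=O)c1c(O)cc(OC)cc1O). The two free ring positions of that ketone are equivalent, so Friedel–Crafts alkylation trans to the 2-phenyl group should give 1-{3-[(2S,4S)-7-(benzyloxy)-5,8-dimethoxy-2-phenylchroman-4-yl]-2,6-dihydroxy-4-methoxyphenyl}ethanone F1. Claisen–Schmidt condensation of F1 with benzaldehyde (KOH, EtOH, rt) then returns to the route at 25.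

**Step 14.** Facial selectivity at the enone β-carbon may be poor, through a mismatch between catalyst and the resident flavan centres, uncatalysed background cyclisation, or erosion by retro-Michael opening. Closure through the hindered hydroxyl may also compete. The fallback gives up catalyst control for separation and recycling. It sets out from 25, which is cyclised without stereocontrol (NaOAc, EtOH, reflux) to a mixture of 26 and its C2 epimer, (2S)-6-[(2S,4S)-7-(benzyloxy)-5,8-dimethoxy-2-phenylchroman-4-yl]-5-hydroxy-7-methoxy-2-phenylchroman-4-one F2. Because ring D is enantiopure the two are diastereomers and should be separable by chromatography or preparative HPLC. F2 is reopened to 25 with KOH in CH3OH followed by cold acidification and cycled again; the route is rejoined at 26.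

**Step 10.** The cation may be captured by the nucleophilic C6 position of ring D of a second molecule, giving oligomers; the sparingly soluble pyrone may react too slowly; or the attack may not be face-selective. The fallback builds the pyrone on the C4 carbon instead of attaching it whole. It sets out from 15, which is ionised with a catalytic acid in excess methyl acetoacetate as a cheap, liquid carbon nucleophile to give methyl 2-[(2S,4S)-7-(benzyloxy)-5,8-dimethoxy-2-phenylchroman-4-yl]-3-oxobutanoate F3 (either configuration at the ester α-carbon). The dianion of F3 (NaH, then n-BuLi, THF, 0 °C) is acylated at the terminal methyl group with N-methoxy-N-methylacetamide to give methyl 2-[(2S,4S)-7-(benzyloxy)-5,8-dimethoxy-2-phenylchroman-4-yl]-3,5-dioxohexanoate F4. Lactonisation of F4 (DBU, toluene, reflux) returns to the route at 18.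

## Further compounds

F1 | step 13 | 1-{3-[(2S,4S)-7-(benzyloxy)-5,8-dimethoxy-2-phenylchroman-4-yl]-2,6-dihydroxy-4-methoxyphenyl}ethanone | CC(=O)c1c(O)cc(OC)c([C@@H]2C[C@@H](c3ccccc3)Oc3c(OC)c(OCc4ccccc4)cc(OC)c32)c1O
F2 | step 14 | (2S)-6-[(2S,4S)-7-(benzyloxy)-5,8-dimethoxy-2-phenylchroman-4-yl]-5-hydroxy-7-methoxy-2-phenylchroman-4-one | COc1cc2c(c(O)c1[C@@H]1C[C@@H](c3ccccc3)Oc3c(OC)c(OCc4ccccc4)cc(OC)c31)C(=O)C[C@@H](c1ccccc1)O2
F3 | step 10 | methyl 2-[(2S,4S)-7-(benzyloxy)-5,8-dimethoxy-2-phenylchroman-4-yl]-3-oxobutanoate | COC(=O)C(C(C)=O)[C@@H]1C[C@@H](c2ccccc2)Oc2c(OC)c(OCc3ccccc3)cc(OC)c21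
F4 | step 10 | methyl 2-[(2S,4S)-7-(benzyloxy)-5,8-dimethoxy-2-phenylchroman-4-yl]-3,5-dioxohexanoate | COC(=O)C(C(=O)CC(C)=O)[C@@H]1C[C@@H](c2ccccc2)Oc2c(OC)c(OCc3ccccc3)cc(OC)c21
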